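At the last reading, 80.0 min after the start, a quarter of the two substrates was left, and I had to say what 4.0 h would bring. In this flask the partner, on a single-handed catalyst made from precatalyst, turns each substrate into the product of its own hand.

in all of them: left-handed substrate 0.73 M; right-handed substrate 0.73 M; precatalyst 15 mol%

| run | partner | remark | time |
|---|---|---|---|
| epsilon | 4 equiv | the very flask that is asked about, followed so far |  |
| flask | 4.00 equiv |  | 4.0 h |

epsilon run (percent of the left-handed substrate and right-handed substrate together charged)

| time / min | left-handed substrate / % | right-handed substrate / % | left-handed product / % |
|---|---|---|---|
| 10.0 | 37 | 46 | 12 |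
| 20.0 | 28 | 35 | 27 |
| 30.0 | 22 | 30 | 35 |
| 40.0 | 16 | 23 | 36 |
| 50.0 | 13 | 20 | 47 |
| 60.0 | 10 | 19 | 50 |
| 80.0 | 10 | 15 | 52 |

(each reading ± 1.5 percentage points)

- part of the left-handed substrate and right-handed substrate charged together that has reacted at 4.0 h
- excess of left-handed product over right-handed product in the product at 4.0 h
- excess of right-handed substrate over left-handed substrate among what is left of the two at 4.0 h

- catalyst is single-handed; left-handed substrate and right-handed substrate are mirror images of each other, charged as a racemate, each of them at the stated concentration
- the analysis behind the earlier runs scatters by 1.5 percentage points, standard deviation
- an excess is the difference of the two amounts in percent of their sum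
- an excess is below zero if the other one leads

I built the flask up step by step. With just the two product-forming steps, left-handed substrate plus left-handed product stays at half of the charge, and the substrate excess keeps climbing. Counting what is missing as right-handed product, the product excess read 38.7% at 80.0 min.

But at 60.0 min the left-handed pair added up to 60.0%, so right-handed substrate had been passing over, as in a dynamic kinetic resolution. Dividing that surplus by the summed substrate difference over time gave an interconversion constant of 0.0235 min⁻¹. The catch-up time, the half-life at which interconversion by itself closes the difference between the substrates, was therefore 14.7 min. For this flask I took the substrate excess, once the substrates vanish more slowly than that, as the product excess times catch-up time over substrate half-life.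

The last addition was the slowing. The substrate half-life grew from 25.1 min early on to 93.4 min between the last two readings, well past the catch-up time. Holding that half-life, I reckoned 92.4% reacted and a substrate excess of 6.09%. The reading of 20.0% at 80.0 min rests on a difference of 5 percentage points with a scatter of 1.5 points on each reading.

The forecast differed from my reckoning: 86% reacted, 38% and 25%, on a rise “which suggests a plateau”.

The flask gave 94.0% reacted, a product excess of 39.8% and a substrate excess of 7.61%.

    left-handed substrate ⇌ right-handed substrate (k = 0.0250 min⁻¹)
    partner + catalyst + left-handed substrate → catalyst + left-handed product (k = 0.820 M⁻² min⁻¹)
    2 catalyst ⇌ resting dimer (K = 670 M⁻¹, k = 2.00 M⁻¹ min⁻¹)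
    precatalyst → catalyst (k = 0.0250 min⁻¹)
    partner + catalyst + right-handed substrate → catalyst + right-handed product (k = 0.270 M⁻² min⁻¹)

Between 2.00 h and 4.0 h the substrates of this flask had a half-life of 88.5 min, longer than the catch-up time of 14.7 min that I had read from the runs, and the rule with that reading gives 6.61% beside the 7.61% that stood there. For the flask with 26 mol% of precatalyst, shortening that half-life in the ratio of free catalyst to 66.7 min gives, with the same reading of the catch-up time, 8.17%, and that flask stands at 9.74%.

(The readings come from a simulation from invented constants, noise included.)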